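1.76 M of first nucleophile was the number I carried into these flasks. In Thursday's run the substrate had lost 93.2% of its charge by 12.0 min and the target, crystals counted in, stood at 17.6%, so the target took 18.9% of the substrate consumed. I took the even split as the zero of my scale: the even-split concentration is the amount of first nucleophile at which the target would take as much of the consumed substrate as the other routes together. At a fixed second nucleophile charge, the target's share is then first nucleophile divided by the sum of first nucleophile and that concentration.

common to all: substrate 0.077 M
- Tuesday's: first nucleophile 0.193 M; second nucleophile 0.11 M; run made earlier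
- Wednesday's: first nucleophile 0.193 M; second nucleophile 0.19 M; run made earlier
- Sunday's: first nucleophile 0.193 M; second nucleophile 0.47 M; run made earlier
- Thursday's: first nucleophile 0.41 M; second nucleophile 0.0924 M; run made earlier
- delta: first nucleophile 0.193 M; second nucleophile 0.0924 M; time 12 min
- alpha: first nucleophile 0.800 M; second nucleophile 0.400 M; time 12 min

| run | time / min | target / % | substrate / % |
|---|---|---|---|
| Tuesday's | 2.50 | 4.8 | 56.4 |
| Tuesday's | 5.00 | 5.9 | 31.6 |
| Tuesday's | 8.00 | 8.4 | 16.1 |
| Tuesday's | 10.0 | 9.1 | 9.6 |
| Tuesday's | 12.0 | 9.0 | 6.1 |
| Wednesday's | 1.00 | 1.6 | 79.9 |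
| Wednesday's | 2.00 | 2.4 | 63.4 |
| Wednesday's | 3.00 | 5.3 | 50.2 |
| Wednesday's | 6.00 | 7.5 | 26.3 |
| Wednesday's | 12.0 | 8.4 | 6.0 |
| Sunday's | 1.00 | 2.5 | 80.3 |
| Sunday's | 3.00 | 4.4 | 50.7 |
| Sunday's | 6.00 | 6.1 | 25.6 |
| Sunday's | 8.00 | 7.2 | 16.2 |
| Sunday's | 12.0 | 7.8 | 6.1 |
| Thursday's | 2.50 | 8.1 | 56.2 |
| Thursday's | 5.00 | 12.7 | 31.8 |
| Thursday's | 8.00 | 16.0 | 16.3 |
| Thursday's | 10.0 | 17.3 | 10.5 |
| Thursday's | 12.0 | 17.6 | 6.8 |

(scatter of a reading: 0.5 percentage points)

- for target the crystals are counted in
- as a solid, counted per litre of solution: crystals
- the earlier runs were read with a standard deviation of 0.5 percentage points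
- on the list of suspects stand: second nucleophile + intermediate -> other capture product; first nucleophile + intermediate -> target; crystals <-> target; intermediate -> solvolysis product; intermediate -> side product; substrate -> intermediate

1. which one finishes higher in amount of target, in percent of the substrate charged ("neither" within 2 percentage points) (delta / alpha / neither)
2. amount of target at the end, in percent of the substrate charged, delta
3. amount of target at the end, in percent of the substrate charged, alpha

The last substrate readings of the four runs lay between 6.0% and 6.8%, so I used their mean, 6.25%, for both flasks. Tuesday's run gave an even-split concentration of 1.82 M and Sunday's 2.13 M, so the readings, with their scatter, put the slope against the second nucleophile charge at 0.861.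

Delta looks nearly like Tuesday's run: the first nucleophile is the same, and the second nucleophile is 0.0924 M against 0.11 M. That gap moves the even-split concentration by 0.0151 M, far less than 1.76 M, so I expected delta to end beside Tuesday's 9.0%. Delta has Thursday's second nucleophile, so I used Thursday's even-split concentration and reckoned 9.26%. For alpha the even-split concentration rises to 2.03 M, still above its 0.800 M of first nucleophile, and I reckoned 26.5%, well above delta. On a repeat, the reading to watch is the target's share of the substrate consumed, with the crystals counted in.

The forecast named alpha, with 9.3% for delta and 26.8% for alpha, slightly above my alpha figure, and said that “the second nucleophile competes only weakly”.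

The flasks gave 9.24% in delta and 27.1% in alpha, so alpha finished higher.

    second nucleophile + intermediate → other capture product (k = 759 L mol⁻¹ min⁻¹)
    first nucleophile + intermediate → target (k = 1130 L mol⁻¹ min⁻¹)
    crystals ⇌ target, rate k3*(cs3 - [target]) while solid is left; crystals form when [target] > cs3 (solubility = 2.70 mM, k = 15.6 min⁻¹)
    intermediate → solvolysis product (k = 1880 min⁻¹)
    intermediate → side product (k = 0.0444 min⁻¹)
    substrate → intermediate (k = 0.227 min⁻¹)

Read backwards, alpha's result gives an even-split concentration of 1.96 M, a little below my 2.03 M. The neighbouring flask is alpha with its first nucleophile cut to 0.48 M, the second nucleophile and the time held. With that concentration, the target's share there is 19.7%, and with 6.56% of the substrate left, the reckoning gives 18.4% target. The neighbouring flask itself ended with 18.4% target.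

All runs stem from a simulated flask from invented constants, noise included.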